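Its constants were chosen freely; the flask was simulated.

Set two amounts side by side in each flask: the free monomer that can still enter chains, and the pre-initiator that can begin them.

| setting | ash | elm |
|---|---|---|
| free monomer | 0.80 M | 0.80 M |
| pre-initiator | 2.2 mol% | 1.2 mol% |
| time | 20 min | 20 min |

    free monomer + initiator → living end + monomer in chains (k1 = 16.0 /M/min)
    pre-initiator ⇌ initiator (K2 = 1.8, k2 = 0.0824 /min)
    living end + monomer in chains → dead end (k3 = 2.28 /M/min)
    free monomer + living end → monomer in chains + living end, rate k4*[living end]*[free monomer] (k4 = 97.0 /M/min)
    monomer in chains + living end → free monomer + living end, rate k5*[living end] as long as [monomer in chains] is above zero (k5 = 43.9 /min)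

- the average divides the monomer in chains by the number of chains begun, living and dead together
- run time (ash): 20 min

1. which of the two ends with the longer chains by the average number of monomer units in a chain (chains begun, living or dead) ("neither" if they lie within 10%) (ash / elm / neither)
2. average number of monomer units in a chain (chains begun, living or dead) at the end, ash
3. average number of monomer units in a chain (chains begun, living or dead) at the end, elm

Follow one living end first. It takes up free monomer at 97.0 /M/min times c(free monomer) and gives it back at 43.9 /min. The two balance at c(free monomer) = 0.453 M, the ceiling, in the field's term the equilibrium monomer concentration. Both flasks start above it, so take the room above the ceiling, 0.347 M, as the free monomer that can go into chains.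

Now count chains. In ash, initiator has a half-life of 0.054 min by its reaction with free monomer as charged. Pre-initiator has 8.4 min by its forward rate. By the way back to pre-initiator, initiator has a half-life of 15.1 min, so leave the way back out of the reckoning. So in ash take pre-initiator conversion as the rate-limiting step of chain starting, and let each pre-initiator converted give one chain. The charges are 0.01760 M in ash and 0.009600 M in elm.

Divide room by charge: 19.7 units per chain in ash, 36.2 in elm. Call this room per chain charged the ceiling length. It is an estimate, not a bound. The room is shared, so elm should end longer, by a factor of 1.84. Stop there. The run lasts 2.38 forward half-lives of pre-initiator, so the count of chains is still incomplete at the end.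

The forecast goes further than this reckoning and counts the chains begun by the end. It names elm, with 22.3 for ash and 36.4 for elm. Its ground: “Initiator is quasi-steady, so chains begun follow pre-initiator conversion”.

The simulation gives 22.2 for ash and 36.6 for elm, so elm ends with the longer chains, as forecast. At that time ash still holds 19.4% of its pre-initiator, and its average stands above its ceiling length of 19.7. Now take the neighbour of ash charged with 1.4 M of free monomer, at the same loading. Its ceiling length is 30.8, and that flask ends at 32.4.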